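**Retrosynthetic overview**

1. Pieces: monomethyl phthalate (1) and mesityl oxide (2) give, through acyl imidazolide 3, the C14 ortho-acylbenzoate 4; 1,4-naphthoquinone (5) is the C10 piece. Both benzene rings are bought.
2. Seven-membered ring (formed first): disconnect the quinol C2–CH bond (conjugate addition, adduct 6) and the quinol C3–C(=O) bond (Claisen-type C-acylation) of ring-closed quinol 7, which leads back to 4 + 5.
3. Furan ring (formed last): disconnect the furan O–C2 bond, i.e. rehydrate through hemiketal 8; radermachol 9 comes from 7 by loss of water only.
4. Overall 4 + 5 → 9 + MeOH + H2O: redox-neutral, no protecting groups.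

Assumption: radermachol has no stereocentre or stereogenic double bond, so it is achiral and needs no enantiocontrol; its biogenesis is taken as the union of a naphthoquinone C10 unit with a lapachol-derived ortho-acylbenzoyl C14 unit (lapachol less C2) by conjugate addition, C-acylation and quinol O-cyclisation.

**Route**

Step 1
Reactants: 1 monomethyl phthalate (2-(methoxycarbonyl)benzoic acid); 2 mesityl oxide (4-methylpent-3-en-2-one)
Product: 4 methyl 2-(5-methyl-3-oxohex-4-enoyl)benzoate, via acyl imidazolide 3 (not isolated)
Conditions: 1, 1,1'-carbonyldiimidazole (1.05 equiv), THF, rt, 1 h; then cannulate into 2 (3.3 equiv)/LiN(SiMe3)2 (3.2 equiv), THF, −78 °C; AcOH (4 equiv) quench at −78 °C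
Reagents that add atoms: none
Why: Crossed Claisen-type C-acylation of a ketone enolate by an acyl imidazolide: LiN(SiMe3)2 at −78 °C deprotonates 2 kinetically at the methyl ketone carbon, 3 is a far better acyl donor than the methyl ester, the product is held as its lithium diketonate (hence the extra enolate, one further equivalent being consumed by the imidazole N–H), and the cold AcOH quench keeps the ortho ester from Dieckmann closure to the 2-acylindane-1,3-dione; no stereocentre is formed.

Step 2
Reactants: 4 methyl 2-(5-methyl-3-oxohex-4-enoyl)benzoate (1.1 equiv); 5 1,4-naphthoquinone (1.0 equiv)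
Product: 7 ring-closed quinol triketone (seven-membered 1,3-diketone ring on the 2,3-bond of naphthalene-1,4-diol; full description in the compound list), via Michael adduct 6 (not isolated)
Conditions: Et3N (0.2 equiv), degassed MeCN, 0 °C to rt, Ar; then MgCl2 (3 equiv), Et3N (6 equiv), 80 °C; 1 M HCl, 0 °C
Reagents that add atoms: none
Why: Proposed new method: a tandem conjugate addition/Claisen-type ring closure, the seven-ring homologue of the Hauser–Kraus Michael–Dieckmann annulation. With only catalytic base the diketone adds to 5 as in the first stage of the Nenitzescu-type quinone/1,3-dicarbonyl reaction, giving neutral quinol 6 with little redox exchange. With MgCl2/excess Et3N the magnesium naphthalene-1,4-diolate of 6 (the bis-enolate of tetralin-1,4-dione) attacks the ortho ester through C3, the only carbonyl that carbon can reach (7-exo-trig), via a six-membered O–Mg–O chelate. The closest known types are MgCl2/Et3N soft-enolisation C-acylation and ortho-specific C–C bond formation of magnesium phenoxides. Methoxide loss gives a chelated 3-acylquinolate as an irreversible sink, and furan closure is held back because the 1,3-diketone is tied up as its magnesium enolate; the CH stereocentre of 6 and 7 is racemic and is erased in step 3.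

Step 3
Reactants: 7 ring-closed quinol triketone
Product: 9 radermachol, via cyclic hemiketal 8 (not isolated)
Conditions: TsOH·H2O (10 mol %), toluene, 4 Å MS, 60 °C, Ar
Reagents that add atoms: none
Why: Paal–Knorr-type cyclodehydration of a 1,4-related hydroxyl/ketone pair: the quinol C1–OH can reach only the exocyclic 3-methylbut-2-enoyl carbonyl (the ring ketone would require a bridged furan), so the 2-(2-methylprop-1-enyl)furan regiochemistry is fixed by ring geometry, furan aromatisation drives loss of water from 8, and the remaining chelated acylnaphthol is the tautomer of the enol–tropone form in the target SMILES; all stereocentres of 7 and 8 vanish and 9 is achiral.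

**Compound list**

1 | monomethyl phthalate (2-(methoxycarbonyl)benzoic acid) | COC(=O)c1ccccc1C(=O)O | starting material
2 | mesityl oxide (4-methylpent-3-en-2-one) | CC(C)=CC(C)=O | starting material
3 | acyl imidazolide, methyl 2-(1H-imidazole-1-carbonyl)benzoate | COC(=O)c1ccccc1C(=O)n1ccnc1 | intermediate
4 | methyl 2-(5-methyl-3-oxohex-4-enoyl)benzoate (drawn as the diketone; largely enolised) | COC(=O)c1ccccc1C(=O)CC(=O)C=C(C)C | intermediate
5 | 1,4-naphthoquinone | O=C1C=CC(=O)c2ccccc12 | starting material
6 | Michael adduct, methyl 2-[2-(1,4-dihydroxynaphthalen-2-yl)-5-methyl-3-oxohex-4-enoyl]benzoate (racemic, enolisable CH) | COC(=O)c1ccccc1C(=O)C(C(=O)C=C(C)C)c1cc(O)c2ccccc2c1O | intermediate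
7 | ring-closed quinol triketone: naphthalene-1,4-diol fused at C2–C3 to a seven-membered ring running C3–C(=O)–(benzene-1,2-diyl)–C(=O)–CH–C2, the CH carrying a 3-methylbut-2-enoyl group (racemic, enolisable CH) | CC(C)=CC(=O)C1C(=O)c2ccccc2C(=O)c2c(O)c3ccccc3c(O)c21 | intermediate
8 | cyclic hemiketal of 7: the C1–OH has added to the exocyclic ketone to give a 2-hydroxy-2-(2-methylprop-1-enyl)-2,3-dihydronaphtho[1,2-b]furan ring (diastereomer mixture, both stereocentres lost on dehydration) | CC(C)=CC1(O)Oc2c3ccccc3c(O)c3c2C1C(=O)c1ccccc1C3=O | intermediate
9 | radermachol: 2-(2-methylprop-1-enyl)naphtho[1,2-b]furan-5-ol whose C3 and C4 are bridged by a benzene-1,2-dicarbonyl unit into a seven-membered ring, drawn as the chelated enol–tropone tautomer; achiral | CC(C)=Cc1oc2c3c(c(O)c4ccccc4c(=O)c13)C(=O)c1ccccc1-2 | target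

**Step count and risks**

Total step count: 3. Longest linear sequence: 3 steps (1 → 4 → 7 → 9).

Steps most likely to fail, in order: step 2, step 1, step 3.

Step 2 is the main risk. The quinol carbon may not be acylated by an unactivated methyl ester under MgCl2/Et3N. Quinol 6 may exchange redox state with 5 and drift to a 2-substituted quinone and a linear furanoquinone. The diketone carbon may close onto the ester and then lose the senecioyl group. The fallback reverses the order of ring formation; it sets out from 4 and 5 and comes back at 9. In(OTf)3 (10 mol %) in MeCN at 50 °C effects Michael addition/cyclodehydration through 6 to give the naphthofuranol keto ester methyl 2-{[5-hydroxy-2-(2-methylprop-1-en-1-yl)naphtho[1,2-b]furan-3-yl]carbonyl}benzoate F2. The direction of this furan closure (alkenyl versus aryl ketone) is not fixed by geometry and must be checked by HMBC. LiOH in THF–H2O then gives the carboxylic acid 2-{[5-hydroxy-2-(2-methylprop-1-en-1-yl)naphtho[1,2-b]furan-3-yl]carbonyl}benzoic acid F3. Electrophilic Friedel–Crafts closure at C4 with P2O5 in MeSO3H (rt to 40 °C) gives 9; the alkene should tolerate this because it is part of a deactivated vinylogous enone.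

Step 1 may give O-acylation, γ-deprotonation of 2, or Dieckmann closure of the product diketonate to 2-(3-methylbut-2-enoyl)indane-1,3-dione. The fallback sets out from 2, with commercial phthalic anhydride in place of 1, and comes back at 4. The lithium enolate of 2 (2.2 equiv, LiN(SiMe3)2, THF, −78 °C) opens the anhydride to the keto acid 2-(5-methyl-3-oxohex-4-enoyl)benzoic acid F1. Its carboxylate can neither cyclise to the indanedione nor be acylated twice. Selective carboxylate methylation (MeI, KHCO3, DMF, rt) gives 4.

Step 3 may fail if acid makes the diketone enol oxygen add to the β,β-dimethyl enone (a 2,2-dimethyl-2,3-dihydropyran-4-one), or if quinol 7 oxidises in air. The fallback sets out from 7 and comes back at 9. Pyrrolidine (2 equiv) in toluene with 4 Å MS at 60 °C converts the exocyclic ketone into the pyrrolidine enaminone F4. Warming with AcOH lets the C1–OH add to the aminated carbon and expel the amine, the furan-forming branch of the Nenitzescu reaction, under buffered conditions.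

**Further compounds**

F1 | step 1 | 2-(5-methyl-3-oxohex-4-enoyl)benzoic acid | OC(=O)c1ccccc1C(=O)CC(=O)C=C(C)C
F2 | step 2 | methyl 2-{[5-hydroxy-2-(2-methylprop-1-en-1-yl)naphtho[1,2-b]furan-3-yl]carbonyl}benzoate | COC(=O)c1ccccc1C(=O)c1c(C=C(C)C)oc2c1cc(O)c1ccccc12
F3 | step 2 | 2-{[5-hydroxy-2-(2-methylprop-1-en-1-yl)naphtho[1,2-b]furan-3-yl]carbonyl}benzoic acid | OC(=O)c1ccccc1C(=O)c1c(C=C(C)C)oc2c1cc(O)c1ccccc12
F4 | step 3 | pyrrolidine enaminone of 7 (pyrrolidin-1-yl on the former exocyclic ketone carbon, C=C to the ring CH carbon) | CC(C)=CC(N1CCCC1)=C1C(=O)c2ccccc2C(=O)c2c(O)c3ccccc3c(O)c21
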